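Each chlorinated ring A is disconnected across C4a-C8a, C5-C6 and C8-C8a into a siloxyalkyne (C4a, C5) and 4-chloro-3-ethoxycyclobutenone (C6, C7, C8, C8a). The feature exploited is the pentasubstituted benzene of ring A: oxygen at C5, C7 and C8a, chlorine at C8 next to the C8a-O1 bond, hydrogen only at C6. One thermal operation builds both such rings with C8a-OH free, C5-O silylated and C7-O ethylated. Ring C can therefore close in only one direction. The precursor is a 4-methoxy diaryl ether carrying two benzyl arms, each ending in a dioxolane-masked C4 carbon bonded to a triisopropylsiloxyalkyne.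

Key step: step 9

Assumption: the target is achiral, so the cyclobutenone is used as the racemate; its stereocentre and those of the transient cascade intermediates vanish on aromatisation.

Step 1
Reactants: 1 chloroacetyl chloride; 2 ethoxyacetylene
Product: 4 4-chloro-3-ethoxycyclobut-2-en-1-one (racemic), via chloroketene 3 (not isolated)
Conditions: Et3N, Et2O, slow addition of 1 to 2 (excess), 0 °C to rt; filter, short-path purification, store cold
Reagents that add atoms: none
Why: Dehydrochlorination gives chloroketene, which is trapped in a ketene/ynol ether (2+2) cycloaddition where the nucleophilic terminal carbon of 2 bonds to the ketene carbonyl carbon, so OEt ends at C3 and Cl at C4, and the single stereocentre forms racemic and is erased later.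

Step 2
Reactants: 5 2-(3-hydroxy-4-methoxyphenyl)acetic acid
Product: 6 methyl 2-(3-hydroxy-4-methoxyphenyl)acetate
Conditions: MeOH, H2SO4 (cat.), reflux
Reagents that add atoms: methanol, CO
Why: Fischer esterification converts the aliphatic acid selectively and leaves the phenol free for the coupling.

Step 3
Reactants: 6 methyl 2-(3-hydroxy-4-methoxyphenyl)acetate; 7 methyl 2-(4-bromophenyl)acetate
Product: 8 diaryl ether diester, methyl 2-{4-methoxy-3-[4-(2-methoxy-2-oxoethyl)phenoxy]phenyl}acetate
Conditions: CuI (10 mol %), N,N-dimethylglycine hydrochloride (30 mol %), Cs2CO3, 1,4-dioxane, 90 °C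
Reagents that add atoms: none
Why: The ligand-accelerated Ullmann diaryl ether synthesis couples ortho-methoxyphenols with unactivated aryl bromides under carbonate base that arylacetic esters tolerate, and it installs both C3 side chains at once.

Step 4
Reactants: 8 diaryl ether diester
Product: 9 bis(N-methoxy-N-methylamide)
Conditions: MeNH(OMe)·HCl, i-PrMgCl, THF, -20 to 0 °C
Reagents that add atoms: N,O-dimethylhydroxylamine hydrochloride, CNOC.Cl
Why: Aminolysis of the esters by the magnesium amide (Weinreb amide formation) is faster than enolisation at this temperature and touches neither aryl ether.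

Step 5
Reactants: 9 bis(N-methoxy-N-methylamide)
Product: 10 bis(trimethylsilyl ynone), each arm ArCH2-C(=O)-C≡C-SiMe3
Conditions: Me3SiC≡CH, n-BuLi, THF, -78 °C; add 9, -78 to 0 °C; pour into cold 0.5 M HCl
Reagents that add atoms: trimethylsilylacetylene, C#C[Si](C)(C)C
Why: In the Weinreb ketone synthesis the chelated tetrahedral adduct prevents over-addition, the weakly basic acetylide does not enolise the amide, and the silyl cap blocks conjugate addition of the released amine.

Step 6
Reactants: 10 bis(trimethylsilyl ynone)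
Product: 11 bis[2-(trimethylsilylethynyl)-1,3-dioxolane]
Conditions: (Me3SiOCH2)2, Me3SiOTf (10 mol %), CH2Cl2, -78 to -20 °C; pyridine quench
Reagents that add atoms: 1,2-bis(trimethylsiloxy)ethane, C[Si](C)(C)OCCO[Si](C)(C)C
Why: Noyori ketalisation is aprotic and cold, so the benzylic ynone neither isomerises nor meets a free diol for conjugate addition, and the five-membered ketal is the smallest mask that keeps C4 at the ketone oxidation level.

Step 7
Reactants: 11 bis[2-(trimethylsilylethynyl)-1,3-dioxolane]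
Product: 12 bis(2-ethynyl-1,3-dioxolane)
Conditions: K2CO3 (cat.), MeOH, rt
Reagents that add atoms: none
Why: Base-catalysed protodesilylation of alkynylsilanes is selective, and ketals and aryl ethers are inert to it.

Step 8
Reactants: 12 bis(2-ethynyl-1,3-dioxolane)
Product: 15 bis(triisopropylsiloxyalkyne), via bis(lithium acetylide) 13 (not isolated), via bis(lithium ynolate) 14 (not isolated)
Conditions: n-BuLi (2.1 equiv), THF, -78 °C; LiOOt-Bu (from t-BuOOH and LiN(SiMe3)2), -78 to 0 °C; i-Pr3SiOTf, -78 to 0 °C; Et3N-deactivated silica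
Reagents that add atoms: tert-butyl hydroperoxide, CC(C)(C)OO; triisopropylsilyl trifluoromethanesulfonate, CC(C)[Si](OS(=O)(=O)C(F)(F)F)(C(C)C)C(C)C
Why: Attack of a lithium acetylide on the oxygen of lithium tert-butyl peroxide is an established route to lithium ynolates, a bulky silyl electrophile traps them on oxygen rather than carbon, and the cyclic ketal makes any alkoxide expulsion from the ynolate reversible.

Step 9
Reactants: 15 bis(triisopropylsiloxyalkyne); 4 4-chloro-3-ethoxycyclobut-2-en-1-one (3 equiv, in portions)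
Product: 20 bis-dioxolane bis-phenol (each ketal carbon bears a 3-chloro-4-ethoxy-2-hydroxy-6-triisopropylsiloxyphenyl ring A), via chlorovinylketene 16 (not isolated), via bis(vinylcyclobutenone) 17 (not isolated), via bis(dienylketene) 18 (not isolated), via bis(cyclohexadienone) 19 (not isolated)
Conditions: toluene (0.5 M), 2,6-di-tert-butyl-4-methylpyridine (10 mol %), argon, sealed tube, 80 °C then 110 °C
Reagents that add atoms: none
Why: This is a Danheiser benzannulation run on both alkynes: 4 opens by four-electron conrotation, chlorine turning outward, to chlorovinylketene 16, whose carbonyl carbon is attacked by the ketal-bearing alkyne carbon while the siloxy-bearing carbon bonds to the ketene CH, giving the 4-vinylcyclobutenones 17. Reversible opening of 17 to the dienylketenes 18 and six-electron disrotatory closure of C8 onto C8a forms each carbocycle as cyclohexadienone 19, which enolises irreversibly to phenol 20, so each ring A is closed by a 6π electrocyclisation. The closest known reaction type is the benzannulation of cyclobutenones with triisopropylsiloxyalkynes to resorcinol monosilyl ethers. The one selectivity needed is the orientation of the (2+2) step, and it is secured by lone-pair polarisation of the ynol ether, which makes the carbon remote from oxygen nucleophilic and so places OH at C8a between the C4 chain and Cl at C8, OSi(i-Pr)3 at C5 and OEt at C7. No stereocentre survives, because those of 4, 17 and 19 are lost on aromatisation. A ketal at C4, rather than a free ynone or a carbinol ether, keeps the alkyne electron-rich and prevents benzylic ionisation of the product to a quinone methide.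

Step 10
Reactants: 20 bis-dioxolane bis-phenol
Product: 21 bis(2-hydroxydeoxybenzoin), each arm ArCH2-C(=O)-(3-chloro-4-ethoxy-2-hydroxy-6-triisopropylsiloxyphenyl)
Conditions: 1 M HCl, THF, rt to 40 °C
Reagents that add atoms: water, O
Why: Acid-catalysed ketal hydrolysis is helped by the electron-rich aryl group and by relief of ortho strain, while aryl triisopropylsilyl ethers resist dilute aqueous acid.

Step 11
Reactants: 21 bis(2-hydroxydeoxybenzoin)
Product: 23 bis(8-chloro-7-ethoxy-5-triisopropylsiloxyisoflavone) 4'-methyl ether, via bis(enaminone) 22 (not isolated)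
Conditions: Me2NCH(OMe)2, toluene, 95 °C; then AcOH, 60 °C
Reagents that add atoms: N,N-dimethylformamide dimethyl acetal, COC(OC)N(C)C
Why: In the formamide-acetal isoflavone synthesis the benzylic methylene condenses to an enaminone, and the C8a phenol, the only free one, displaces dimethylamine by 6-endo addition-elimination, which fixes chlorine at C8 rather than C6.

Step 12
Reactants: 23 bis(8-chloro-7-ethoxy-5-triisopropylsiloxyisoflavone) 4'-methyl ether
Product: 24 bis(8-chloro-7-ethoxy-5-hydroxyisoflavone) 4'-methyl ether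
Conditions: Bu4NF, AcOH, THF, 0 °C
Reagents that add atoms: none
Why: Fluoride cleaves the aryl Si-O bond quickly, and the acetic acid buffer protects the pyranone from nucleophilic ring opening.

Step 13
Reactants: 24 bis(8-chloro-7-ethoxy-5-hydroxyisoflavone) 4'-methyl ether
Product: 25 bisoflavolin M
Conditions: BBr3 (12 equiv), CH2Cl2, -78 °C to rt; ice-water
Reagents that add atoms: none
Why: BBr3 cleaves aryl alkyl ethers by bromide attack on the alkyl carbon of the boron-complexed ether, so both ethyl ethers and the methyl ether fall while the diaryl ether, the aryl chlorides and the chromone core are inert.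

Compound list
1 | chloroacetyl chloride | ClCC(Cl)=O | starting material
2 | ethoxyacetylene | CCOC#C | starting material
3 | chloroketene | ClC=C=O | intermediate
4 | 4-chloro-3-ethoxycyclobut-2-en-1-one (racemic) | CCOC1=CC(=O)C1Cl | intermediate
5 | 2-(3-hydroxy-4-methoxyphenyl)acetic acid | COc1ccc(CC(=O)O)cc1O | starting material
6 | methyl 2-(3-hydroxy-4-methoxyphenyl)acetate | COC(=O)Cc1ccc(OC)c(O)c1 | intermediate
7 | methyl 2-(4-bromophenyl)acetate | COC(=O)Cc1ccc(Br)cc1 | starting material
8 | methyl 2-{4-methoxy-3-[4-(2-methoxy-2-oxoethyl)phenoxy]phenyl}acetate | COC(=O)Cc1ccc(Oc2cc(CC(=O)OC)ccc2OC)cc1 | intermediate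
9 | bis(N-methoxy-N-methylamide) of the diaryl ether diacid | CON(C)C(=O)Cc1ccc(Oc2cc(CC(=O)N(C)OC)ccc2OC)cc1 | intermediate
10 | 1-{4-methoxy-3-[4-(2-oxo-4-trimethylsilylbut-3-yn-1-yl)phenoxy]phenyl}-4-trimethylsilylbut-3-yn-2-one | COc1ccc(CC(=O)C#C[Si](C)(C)C)cc1Oc1ccc(CC(=O)C#C[Si](C)(C)C)cc1 | intermediate
11 | bis-dioxolane of 10 (each C=O as 1,3-dioxolane-2,2-diyl) | COc1ccc(CC2(C#C[Si](C)(C)C)OCCO2)cc1Oc1ccc(CC2(C#C[Si](C)(C)C)OCCO2)cc1 | intermediate
12 | 2-ethynyl-2-{4-[5-((2-ethynyl-1,3-dioxolan-2-yl)methyl)-2-methoxyphenoxy]benzyl}-1,3-dioxolane | COc1ccc(CC2(C#C)OCCO2)cc1Oc1ccc(CC2(C#C)OCCO2)cc1 | intermediate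
13 | bis(lithium acetylide) of 12 | COc1ccc(CC2(C#C[Li])OCCO2)cc1Oc1ccc(CC2(C#C[Li])OCCO2)cc1 | intermediate
14 | bis(lithium ynolate) | COc1ccc(CC2(C#CO[Li])OCCO2)cc1Oc1ccc(CC2(C#CO[Li])OCCO2)cc1 | intermediate
15 | bis(triisopropylsiloxyalkyne) (12 with each terminal C-H replaced by C-OSi(i-Pr)3) | CC(C)[Si](OC#CC1(Cc2ccc(Oc3cc(CC4(C#CO[Si](C(C)C)(C(C)C)C(C)C)OCCO4)ccc3OC)cc2)OCCO1)(C(C)C)C(C)C | intermediate
16 | (Z)-4-chloro-3-ethoxybuta-1,3-dien-1-one (chlorovinylketene, Cl trans to the ketene carbon chain) | O=C=C/C(OCC)=C/Cl | intermediate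
17 | bis[4-(2-chloro-1-ethoxyvinyl)-3-triisopropylsiloxycyclobut-2-enon-2-yl] adduct (ring stereocentres unassigned) | COc1ccc(CC2(OCCO2)C2=C(O[Si](C(C)C)(C(C)C)C(C)C)C(/C(OCC)=C/Cl)C2=O)cc1Oc1ccc(CC2(OCCO2)C2=C(O[Si](C(C)C)(C(C)C)C(C)C)C(/C(OCC)=C/Cl)C2=O)cc1 | intermediate
18 | bis(dienylketene), central alkene with the chain ends cis | COc1ccc(CC2(OCCO2)C(=C=O)/C(O[Si](C(C)C)(C(C)C)C(C)C)=C\C(OCC)=C\Cl)cc1Oc1ccc(CC2(OCCO2)C(=C=O)/C(O[Si](C(C)C)(C(C)C)C(C)C)=C\C(OCC)=C\Cl)cc1 | intermediate
19 | bis(6-chloro-5-ethoxy-3-triisopropylsiloxycyclohexa-2,4-dienon-2-yl) compound (stereocentres unassigned) | COc1ccc(CC2(OCCO2)C2=C(O[Si](C(C)C)(C(C)C)C(C)C)C=C(OCC)C(Cl)C2=O)cc1Oc1ccc(CC2(OCCO2)C2=C(O[Si](C(C)C)(C(C)C)C(C)C)C=C(OCC)C(Cl)C2=O)cc1 | intermediate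
20 | bis-dioxolane with two 3-chloro-4-ethoxy-2-hydroxy-6-(triisopropylsiloxy)phenyl A rings | CCOc1cc(O[Si](C(C)C)(C(C)C)C(C)C)c(C2(Cc3ccc(Oc4cc(CC5(c6c(O[Si](C(C)C)(C(C)C)C(C)C)cc(OCC)c(Cl)c6O)OCCO5)ccc4OC)cc3)OCCO2)c(O)c1Cl | intermediate
21 | bis(2-hydroxydeoxybenzoin) | CCOc1cc(O[Si](C(C)C)(C(C)C)C(C)C)c(C(=O)Cc2ccc(Oc3cc(CC(=O)c4c(O[Si](C(C)C)(C(C)C)C(C)C)cc(OCC)c(Cl)c4O)ccc3OC)cc2)c(O)c1Cl | intermediate
22 | bis(enaminone), alkene geometry labile | CCOc1cc(O[Si](C(C)C)(C(C)C)C(C)C)c(C(=O)C(=CN(C)C)c2ccc(Oc3cc(C(=CN(C)C)C(=O)c4c(O[Si](C(C)C)(C(C)C)C(C)C)cc(OCC)c(Cl)c4O)ccc3OC)cc2)c(O)c1Cl | intermediate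
23 | bis(8-chloro-7-ethoxy-5-triisopropylsiloxyisoflavone) 4'-methyl ether | CCOc1cc(O[Si](C(C)C)(C(C)C)C(C)C)c2c(=O)c(-c3ccc(Oc4cc(-c5coc6c(Cl)c(OCC)cc(O[Si](C(C)C)(C(C)C)C(C)C)c6c5=O)ccc4OC)cc3)coc2c1Cl | intermediate
24 | bis(8-chloro-7-ethoxy-5-hydroxyisoflavone) 4'-methyl ether | CCOc1cc(O)c2c(=O)c(-c3ccc(Oc4cc(-c5coc6c(Cl)c(OCC)cc(O)c6c5=O)ccc4OC)cc3)coc2c1Cl | intermediate
25 | bisoflavolin M | O=c1c(-c2ccc(Oc3cc(-c4coc5c(Cl)c(O)cc(O)c5c4=O)ccc3O)cc2)coc2c(Cl)c(O)cc(O)c12 | target

Total steps: 13. Longest linear sequence: 12 (steps 2 to 13, from 5 to 25).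

Steps most likely to fail

Step 9. Capture of the short-lived chlorovinylketene by an alkyne that is hindered and inductively deactivated by the ketal may be slower than ketene dimerisation or acylation of the newly formed phenols. The cascade may also stall at the vinylcyclobutenone stage on one arm.

The fallback gives up ring construction and buys ring A. It sets out from 8 and comes back at 25.
- LiOH in THF/H2O gives the diaryl ether diacid F1.
- Friedel-Crafts acylation of commercial 2-chloro-1,3,5-trimethoxybenzene with F1 in P2O5/MeSO3H gives the bis(3-chloro-2,4,6-trimethoxyphenyl ketone) F2.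
- BCl3 (one equivalent per ketone, CH2Cl2, -78 to 0 °C) should remove, through the carbonyl chelate, the ortho methyl ether that chlorine forces out of plane. This gives the bis(3-chloro-2-hydroxy-4,6-dimethoxyphenyl ketone) F3.
- Me2NCH(OMe)2 closes it to the bis(8-chloro-5,7-dimethoxyisoflavone) F4, and BBr3 gives 25.
- In this variant the differentiation of the two ortho oxygens rests on the demethylation preference rather than on the ring synthesis.

Step 8. Oxygen transfer from the peroxide to an acetylide made less nucleophilic by the ketal may be sluggish. During the hours at 0 °C the ynolate may lose alkoxide from the adjacent ketal carbon and decompose.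

The fallback reaches the ynolate at low temperature by an alkynyl ester route. It sets out from 12 and comes back at 14.
- PhI(OH)OTs with 4 Å sieves in CH2Cl2 gives the bis(alkynyl(phenyl)iodonium tosylate) F5.
- Catalytic CuOTf in MeCN collapses it with loss of iodobenzene to the bis(alkynyl tosylate) F6.
- MeLi in THF at -78 °C attacks sulfur and releases 14, which is silylated at once at -78 °C to give 15.

Step 1. Chloroketene may polymerise, and the ynol ether may be consumed by the acid chloride or by the ammonium salt before cycloaddition occurs.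

The fallback uses the better-behaved dihaloketene. It sets out from 2 and comes back at 4.
- Trichloroacetyl chloride and activated Zn dust in Et2O/DME generate dichloroketene F7.
- F7 adds to 2 to give 4,4-dichloro-3-ethoxycyclobut-2-en-1-one F8.
- Controlled reduction with Zn dust, AcOH and TMEDA in EtOH at 0 °C is stopped after loss of the first, more easily reduced chlorine, which gives 4.

Further compounds
F1 | step 9 | 2-{3-[4-(carboxymethyl)phenoxy]-4-methoxyphenyl}acetic acid | COc1ccc(CC(=O)O)cc1Oc1ccc(CC(=O)O)cc1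
F2 | step 9 | bis(3-chloro-2,4,6-trimethoxyphenyl ketone) | COc1ccc(CC(=O)c2c(OC)cc(OC)c(Cl)c2OC)cc1Oc1ccc(CC(=O)c2c(OC)cc(OC)c(Cl)c2OC)cc1
F3 | step 9 | bis(3-chloro-2-hydroxy-4,6-dimethoxyphenyl ketone) | COc1ccc(CC(=O)c2c(OC)cc(OC)c(Cl)c2O)cc1Oc1ccc(CC(=O)c2c(OC)cc(OC)c(Cl)c2O)cc1
F4 | step 9 | bis(8-chloro-5,7-dimethoxyisoflavone) 4'-methyl ether | COc1ccc(-c2coc3c(Cl)c(OC)cc(OC)c3c2=O)cc1Oc1ccc(-c2coc3c(Cl)c(OC)cc(OC)c3c2=O)cc1
F5 | step 8 | bis(alkynyl(phenyl)iodonium tosylate) of 12 | COc1ccc(CC2(C#C[I+]c3ccccc3)OCCO2)cc1Oc1ccc(CC2(C#C[I+]c3ccccc3)OCCO2)cc1.Cc1ccc(S(=O)(=O)[O-])cc1.Cc1ccc(S(=O)(=O)[O-])cc1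
F6 | step 8 | bis(alkynyl tosylate) | COc1ccc(CC2(C#COS(=O)(=O)c3ccc(C)cc3)OCCO2)cc1Oc1ccc(CC2(C#COS(=O)(=O)c3ccc(C)cc3)OCCO2)cc1
F7 | step 1 | dichloroketene | ClC(Cl)=C=O
F8 | step 1 | 4,4-dichloro-3-ethoxycyclobut-2-en-1-one | CCOC1=CC(=O)C1(Cl)Cl
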